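**Retrosynthetic overview**

1. Ring A is numbered C1 (carrying the chain C7-C8-C9(=O)-pyrrole B), C2 (OH), C3 and C4 (H), C5 (aroyl to pyrrole C), C6 (OH). The route rests on C7 at C1 being flanked by the oxygens at C2 and C6: 3-methoxybenzyne can take up the oxygen (at C2) and the carbonyl carbon C7 (at C1) of a C7-C8-C9 enal in one event, its methoxy group being the future C6 oxygen.
2. Last disconnections: O-demethylation, then the ring A-aroyl bond by Fries rearrangement of the C2-O ester. Once both oxygens are free, ring A is symmetric about the C1-C4 axis, so acyl migration ortho or para to the ester oxygen converges on the target pattern.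
3. The C2 phenol and the C9 ketone are unmasked by hydrolysis of a 2-pyrrolyl-4H-chromene (a cyclic enol ether), reached from the 2H-chromene by a base-mediated prototropic shift and N-SEM removal.
4. The 2H-chromene comes from the aryne and an N-SEM (E)-3-(4,5-dichloropyrrol-2-yl)acrolein by C=O insertion, 4-pi opening and oxa-6-pi closure. The pyran is the only ring built and is reopened later; rings A, B and C are bought in.
5. The enal comes from pyrrole-2-carbaldehyde by 4,5-dichlorination, N-SEM protection and Wittig homologation; the same dichloroaldehyde is oxidised to the acid that supplies the aroyl unit.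

Key step: step 4

Remark: SEM = 2-(trimethylsilyl)ethoxymethyl. The target is achiral; the one stereocentre made in step 4 is racemic and is removed in step 5.

**Route**

Step 1
Reactants: 1 pyrrole-2-carbaldehyde
Product: 2 4,5-dichloro-1H-pyrrole-2-carbaldehyde
Conditions: SO2Cl2 (2.1 equiv), CH2Cl2, 0 °C to rt
Reagents that add atoms: sulfuryl chloride, O=S(=O)(Cl)Cl
Why: Electrophilic aromatic chlorination of a 2-acylpyrrole should go to C4 and C5 (either monochloride converges on the 4,5-dichloride), while C3 next to the formyl group is the least reactive site and is spared at this stoichiometry.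

Step 2
Reactants: 2 4,5-dichloro-1H-pyrrole-2-carbaldehyde
Product: 3 4,5-dichloro-1-(2-trimethylsilylethoxymethyl)pyrrole-2-carbaldehyde
Conditions: NaH, DMF, 0 °C; SEMCl, 0 °C to rt
Reagents that add atoms: 2-(trimethylsilyl)ethoxymethyl chloride, C[Si](C)(C)CCOCCl
Why: N-alkylation of the acidic acylpyrrole anion with SEMCl blocks the N-H (which an aryne would arylate) with a group that keeps the pyrrole a donor and tolerates CsF at room temperature.

Step 3
Reactants: 3 4,5-dichloro-1-(2-trimethylsilylethoxymethyl)pyrrole-2-carbaldehyde; 4 (triphenylphosphoranylidene)acetaldehyde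
Product: 5 (E)-3-[4,5-dichloro-1-(2-trimethylsilylethoxymethyl)pyrrol-2-yl]acrylaldehyde
Conditions: 4 (1.2 equiv), toluene, 90 °C
Reagents that add atoms: none
Why: Wittig olefination with a stabilised ylide should give the (E)-enal; a second homologation is held back by the limited ylide charge and by the lower electrophilicity of the doubly vinylogous product aldehyde.

Step 4
Reactants: 5 (E)-3-[4,5-dichloro-1-(2-trimethylsilylethoxymethyl)pyrrol-2-yl]acrylaldehyde (1.5 equiv); 6 3-methoxy-2-(trimethylsilyl)phenyl trifluoromethanesulfonate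
Product: 10 racemic 2-[4,5-dichloro-1-(2-trimethylsilylethoxymethyl)pyrrol-2-yl]-5-methoxy-2H-chromene, via 3-methoxybenzyne 7 (not isolated), via 2-alkenyl-3-methoxy-2H-benzoxete 8 (not isolated), via ortho-quinone methide 9 (not isolated)
Conditions: CsF (3 equiv), MeCN, rt, 6 added slowly to 5 and CsF
Reagents that add atoms: none
Why: Fluoride-induced 1,2-elimination of 6 releases 3-methoxybenzyne 7, which is attacked by the carbonyl oxygen of the vinylogous-amide-like enal 5 at the carbon remote from OMe (the future C2), and the aryl anion thus placed next to OMe (C1, inductively stabilised) closes on the oxocarbenium carbon C7 to benzoxete 8, a formal (2+2) addition across C=O. Conrotatory 4-pi opening of 8 gives ortho-quinone methide 9, a 1-oxatriene, in which the C6 methoxy group disfavours the geometry that turns the alkenyl chain towards it and so keeps the chain beside the quinoid oxygen. A thermally allowed disrotatory oxa-6-pi electrocyclisation then forms O-C9 and the pyran ring and restores the aromaticity of ring A. The closest known reaction type is the insertion of arynes into the C=O bond of formamides and of alpha,beta-unsaturated aldehydes, which gives ortho-quinone methides and 2H-chromenes. The only new stereocentre (C9, chromene C2) forms without any controlling element as a racemate, which is acceptable because it becomes trigonal in step 5. The step needs regioselective addition to the unsymmetrical aryne, secured by the methoxy group, and carbonyl addition in preference to cycloaddition at the pyrrole or the styrene-like C=C, favoured by the donor pyrrole that raises oxygen nucleophilicity, by the crowded chlorinated pyrrole and by slow release of the aryne into excess 5.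

Step 5
Reactants: 10 racemic 2-[4,5-dichloro-1-(2-trimethylsilylethoxymethyl)pyrrol-2-yl]-5-methoxy-2H-chromene
Product: 11 2-[4,5-dichloro-1-(2-trimethylsilylethoxymethyl)pyrrol-2-yl]-5-methoxy-4H-chromene
Conditions: KOtBu (0.3 equiv), DMSO, rt, argon
Reagents that add atoms: none
Why: Base-mediated allyl ether to enol ether isomerisation: the C2-H (alpha to oxygen, allylic and pyrrolyl-substituted) is removed, and reprotonation of the delocalised anion at C4 should give the enol ether, which is conjugated with the ring oxygen and the pyrrole.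

Step 6
Reactants: 11 2-[4,5-dichloro-1-(2-trimethylsilylethoxymethyl)pyrrol-2-yl]-5-methoxy-4H-chromene
Product: 12 2-(4,5-dichloro-1H-pyrrol-2-yl)-5-methoxy-4H-chromene
Conditions: TBAF (4 equiv), THF, 65 °C; aq NH4Cl work-up
Reagents that add atoms: none
Why: Fluoride attack at silicon with loss of ethylene leaves an N-CH2-O anion that expels formaldehyde from the dichloropyrrolide (standard N-SEM cleavage), done here while ring A carries no free phenol that could be hydroxymethylated and before any Lewis acid is used.

Step 7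
Reactants: 12 2-(4,5-dichloro-1H-pyrrol-2-yl)-5-methoxy-4H-chromene
Product: 13 1-(4,5-dichloro-1H-pyrrol-2-yl)-3-(2-hydroxy-6-methoxyphenyl)propan-1-one
Conditions: 1 M HCl, THF, rt
Reagents that add atoms: water, O
Why: Acid hydrolysis of the aryl enol ether (C-protonation to a pyrrole-stabilised oxocarbenium ion, addition of water, collapse of the hemiketal) should free the C2 phenol and the C9 ketone, the open form being favoured as a conjugated 2-acylpyrrole.

Step 8
Reactants: 2 4,5-dichloro-1H-pyrrole-2-carbaldehyde
Product: 14 4,5-dichloro-1H-pyrrole-2-carboxylic acid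
Conditions: NaClO2, NaH2PO4, 2-methyl-2-butene, t-BuOH/H2O, rt
Reagents that add atoms: sodium chlorite, [Na+].[O-]Cl=O
Why: Pinnick oxidation converts the aldehyde into the acid, with 2-methyl-2-butene taking up the hypochlorous acid so that the deactivated pyrrole C3 is not chlorinated.

Step 9
Reactants: 13 1-(4,5-dichloro-1H-pyrrol-2-yl)-3-(2-hydroxy-6-methoxyphenyl)propan-1-one; 14 4,5-dichloro-1H-pyrrole-2-carboxylic acid
Product: 15 2-[3-(4,5-dichloro-1H-pyrrol-2-yl)-3-oxopropyl]-3-methoxyphenyl 4,5-dichloro-1H-pyrrole-2-carboxylate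
Conditions: EDC·HCl (1.2 equiv), DMAP (0.1 equiv), CH2Cl2, 0 °C to rt
Reagents that add atoms: none
Why: Steglich esterification should acylate the phenol oxygen, which is far more nucleophilic than either pyrrole N-H (whose lone pairs belong to the aromatic sextets).

Step 10
Reactants: 15 2-[3-(4,5-dichloro-1H-pyrrol-2-yl)-3-oxopropyl]-3-methoxyphenyl 4,5-dichloro-1H-pyrrole-2-carboxylate
Product: 16 1-(4,5-dichloro-1H-pyrrol-2-yl)-3-[3-(4,5-dichloro-1H-pyrrole-2-carbonyl)-2-hydroxy-6-methoxyphenyl]propan-1-one
Conditions: TiCl4 (4 equiv), ClCH2CH2Cl, rt to 70 °C; then 1 M HCl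
Reagents that add atoms: none
Why: Lewis-acid Fries rearrangement: the pyrrole-stabilised acylium ion released from the ester should re-enter ring A at the carbon ortho to the phenoxide oxygen and para to OMe (chelation-favoured), and any isomer acylated para to that oxygen gives the same compound after step 11 and need not be removed.

Step 11
Reactants: 16 1-(4,5-dichloro-1H-pyrrol-2-yl)-3-[3-(4,5-dichloro-1H-pyrrole-2-carbonyl)-2-hydroxy-6-methoxyphenyl]propan-1-one
Product: 17 dihydrotetrachlorizine
Conditions: BBr3 (8 equiv), CH2Cl2, −78 °C to rt; then MeOH, H2O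
Reagents that add atoms: none
Why: BBr3 cleavage of the aryl methyl ether (bromide attack on the O-methyl of the borane-complexed ether), with excess reagent to saturate the ketones and N-H groups, should free the second resorcinol hydroxyl and leave the aroyl group next to a hydroxyl, as at C5 and C6 of the target.

**Compound list**

1 | pyrrole-2-carbaldehyde | O=Cc1ccc[nH]1 | starting material
2 | 4,5-dichloro-1H-pyrrole-2-carbaldehyde | O=Cc1cc(Cl)c(Cl)[nH]1 | intermediate
3 | 4,5-dichloro-1-(2-trimethylsilylethoxymethyl)pyrrole-2-carbaldehyde | O=Cc1cc(Cl)c(Cl)n1COCC[Si](C)(C)C | intermediate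
4 | (triphenylphosphoranylidene)acetaldehyde | O=CC=P(c1ccccc1)(c1ccccc1)c1ccccc1 | starting material
5 | (E)-3-[4,5-dichloro-1-(2-trimethylsilylethoxymethyl)pyrrol-2-yl]acrylaldehyde | O=C/C=C/c1cc(Cl)c(Cl)n1COCC[Si](C)(C)C | intermediate
6 | 3-methoxy-2-(trimethylsilyl)phenyl trifluoromethanesulfonate | COc1cccc(OS(=O)(=O)C(F)(F)F)c1[Si](C)(C)C | starting material
7 | 3-methoxybenzyne | COC1=CC=CC#C1 | intermediate (not isolated)
8 | 2-{(E)-2-[4,5-dichloro-1-(2-trimethylsilylethoxymethyl)pyrrol-2-yl]ethenyl}-3-methoxy-2H-benzoxete | COc1cccc2OC(/C=C/c3cc(Cl)c(Cl)n3COCC[Si](C)(C)C)c12 | intermediate (not isolated)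
9 | ortho-quinone methide, 5-methoxy-6-{(E)-3-[4,5-dichloro-1-(2-trimethylsilylethoxymethyl)pyrrol-2-yl]prop-2-enylidene}cyclohexa-2,4-dien-1-one, chain syn to the carbonyl oxygen | COC1=CC=CC(=O)/C1=C\C=C\c1cc(Cl)c(Cl)n1COCC[Si](C)(C)C | intermediate (not isolated)
10 | racemic 2-[4,5-dichloro-1-(2-trimethylsilylethoxymethyl)pyrrol-2-yl]-5-methoxy-2H-chromene | COc1cccc2OC(c3cc(Cl)c(Cl)n3COCC[Si](C)(C)C)C=Cc12 | intermediate
11 | 2-[4,5-dichloro-1-(2-trimethylsilylethoxymethyl)pyrrol-2-yl]-5-methoxy-4H-chromene | COc1cccc2OC(c3cc(Cl)c(Cl)n3COCC[Si](C)(C)C)=CCc12 | intermediate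
12 | 2-(4,5-dichloro-1H-pyrrol-2-yl)-5-methoxy-4H-chromene | COc1cccc2OC(c3cc(Cl)c(Cl)[nH]3)=CCc12 | intermediate
13 | 1-(4,5-dichloro-1H-pyrrol-2-yl)-3-(2-hydroxy-6-methoxyphenyl)propan-1-one | COc1cccc(O)c1CCC(=O)c1cc(Cl)c(Cl)[nH]1 | intermediate
14 | 4,5-dichloro-1H-pyrrole-2-carboxylic acid | O=C(O)c1cc(Cl)c(Cl)[nH]1 | intermediate
15 | 2-[3-(4,5-dichloro-1H-pyrrol-2-yl)-3-oxopropyl]-3-methoxyphenyl 4,5-dichloro-1H-pyrrole-2-carboxylate | COc1cccc(OC(=O)c2cc(Cl)c(Cl)[nH]2)c1CCC(=O)c1cc(Cl)c(Cl)[nH]1 | intermediate
16 | 1-(4,5-dichloro-1H-pyrrol-2-yl)-3-[3-(4,5-dichloro-1H-pyrrole-2-carbonyl)-2-hydroxy-6-methoxyphenyl]propan-1-one | COc1ccc(C(=O)c2cc(Cl)c(Cl)[nH]2)c(O)c1CCC(=O)c1cc(Cl)c(Cl)[nH]1 | intermediate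
17 | dihydrotetrachlorizine, 1-(4,5-dichloro-1H-pyrrol-2-yl)-3-[3-(4,5-dichloro-1H-pyrrole-2-carbonyl)-2,6-dihydroxyphenyl]propan-1-one | O=C(CCc1c(O)ccc(C(=O)c2cc(Cl)c(Cl)[nH]2)c1O)c1cc(Cl)c(Cl)[nH]1 | target

**Step count and risks**

Total step count: 11. Longest linear sequence: 10 steps (steps 1 to 7 and 9 to 11 from pyrrole-2-carbaldehyde); step 8 is a one-step branch from 2.

The three steps most likely to fail:

- **Step 4.** The carbonyl oxygen of 5 may add to the aryne too slowly, so that the aryne is consumed by cycloaddition across the pyrrole or the alkene, or a second aryne captures the ortho-quinone methide before it closes. Fallback, setting out from enal 5 and returning at 10: 3-methoxyphenol is protected (MOMCl, i-Pr2NEt) as 1-methoxy-3-(methoxymethoxy)benzene F1. n-BuLi in THF at 0 °C lithiates F1 between its two oxygens to [2-methoxy-6-(methoxymethoxy)phenyl]lithium F2. 1,2-Addition of F2 to 5 at −78 °C gives the racemic carbinol (E)-1-[2-methoxy-6-(methoxymethoxy)phenyl]-3-[4,5-dichloro-1-(2-trimethylsilylethoxymethyl)pyrrol-2-yl]prop-2-en-1-ol F3. Mild acid (HCl in MeOH, rt) removes the MOM group to give the phenol carbinol (E)-1-(2-hydroxy-6-methoxyphenyl)-3-[4,5-dichloro-1-(2-trimethylsilylethoxymethyl)pyrrol-2-yl]prop-2-en-1-ol F4, which loses water to the same ortho-quinone methide 9 and closes to 10. Directed lithiation places C7 between the two oxygens, as the aryne does.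

- **Step 5.** The prototropic shift may stop at an equilibrium mixture of the 2H- and 4H-chromenes, or the delocalised anion may decompose or be oxidised by traces of air. Fallback, setting out from 10 and returning at 13 (bypassing 11 and 12): hydride abstraction from C2 with Ph3C BF4 in CH2Cl2 gives 2-[4,5-dichloro-1-(2-trimethylsilylethoxymethyl)pyrrol-2-yl]-5-methoxychromenylium tetrafluoroborate F5. Aqueous NaHCO3 in MeCN hydrates C2 and opens the hemiketal to the chalcone-type enone (E)-3-(2-hydroxy-6-methoxyphenyl)-1-[4,5-dichloro-1-(2-trimethylsilylethoxymethyl)pyrrol-2-yl]prop-2-en-1-one F6. Conjugate reduction with [(Ph3P)CuH]6 in wet THF gives 3-(2-hydroxy-6-methoxyphenyl)-1-[4,5-dichloro-1-(2-trimethylsilylethoxymethyl)pyrrol-2-yl]propan-1-one F7. TBAF with ethylenediamine as formaldehyde scavenger (THF, 65 °C) then removes the SEM group to give 13.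

- **Step 10.** The acylium ion may fail to recombine with ring A, so that the ester is only cleaved back to 13, or the Lewis acid may degrade the two acylpyrroles. Fallback, setting out from 13 and returning at 17 (bypassing 15 and 16): BBr3 in CH2Cl2 demethylates 13 to the symmetric resorcinol 1-(4,5-dichloro-1H-pyrrol-2-yl)-3-(2,6-dihydroxyphenyl)propan-1-one F8. Acid 14 is converted with (COCl)2 and catalytic DMF into 4,5-dichloro-1H-pyrrole-2-carbonyl chloride F9. Friedel-Crafts acylation of F8 with F9 (AlCl3, nitrobenzene, rt to 50 °C) attacks one of the two equivalent activated ring positions and should give 17 directly.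

**Further compounds**

F1 | step 4 | 1-methoxy-3-(methoxymethoxy)benzene | COCOc1cccc(OC)c1
F2 | step 4 | [2-methoxy-6-(methoxymethoxy)phenyl]lithium | [Li]c1c(OC)cccc1OCOC
F3 | step 4 | racemic (E)-1-[2-methoxy-6-(methoxymethoxy)phenyl]-3-[4,5-dichloro-1-(2-trimethylsilylethoxymethyl)pyrrol-2-yl]prop-2-en-1-ol | COCOc1cccc(OC)c1C(O)/C=C/c1cc(Cl)c(Cl)n1COCC[Si](C)(C)C
F4 | step 4 | racemic (E)-1-(2-hydroxy-6-methoxyphenyl)-3-[4,5-dichloro-1-(2-trimethylsilylethoxymethyl)pyrrol-2-yl]prop-2-en-1-ol | COc1cccc(O)c1C(O)/C=C/c1cc(Cl)c(Cl)n1COCC[Si](C)(C)C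
F5 | step 5 | 2-[4,5-dichloro-1-(2-trimethylsilylethoxymethyl)pyrrol-2-yl]-5-methoxychromenylium tetrafluoroborate | COc1cccc2[o+]c(-c3cc(Cl)c(Cl)n3COCC[Si](C)(C)C)ccc12.F[B-](F)(F)F
F6 | step 5 | (E)-3-(2-hydroxy-6-methoxyphenyl)-1-[4,5-dichloro-1-(2-trimethylsilylethoxymethyl)pyrrol-2-yl]prop-2-en-1-one | COc1cccc(O)c1/C=C/C(=O)c1cc(Cl)c(Cl)n1COCC[Si](C)(C)C
F7 | step 5 | 3-(2-hydroxy-6-methoxyphenyl)-1-[4,5-dichloro-1-(2-trimethylsilylethoxymethyl)pyrrol-2-yl]propan-1-one | COc1cccc(O)c1CCC(=O)c1cc(Cl)c(Cl)n1COCC[Si](C)(C)C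
F8 | step 10 | 1-(4,5-dichloro-1H-pyrrol-2-yl)-3-(2,6-dihydroxyphenyl)propan-1-one | Oc1cccc(O)c1CCC(=O)c1cc(Cl)c(Cl)[nH]1
F9 | step 10 | 4,5-dichloro-1H-pyrrole-2-carbonyl chloride | O=C(Cl)c1cc(Cl)c(Cl)[nH]1
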